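The route rests on disconnecting the pyrrole C2–C3 bond. The three chlorinated pyrrole carbons C3, C4 and C5 are the three carbons of trichloroacryloyl chloride, and pyrrole C2 starts as a CH2 group made acidic by oxazole C2 and an amide nitrogen. In a single operation a hindered lithium amide turns this CH2 into a carbanion that adds to the CCl2 terminus and ejects chloride, delivering a 3,4-dichloro-γ-lactam with the oxazole in place; the third chlorine arrives when the lactam C=O is later exchanged for C–Cl. The cyclisation substrate is an N-cumyl-N-(oxazol-2-ylmethyl) trichloroacrylamide whose 5-(4-methoxyphenyl)oxazole already bears its C4 chlorine, so the base meets no oxazole C–H and no chlorination is needed afterwards.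

Key step: step 6

Remark: lactams 12 and 13 are drawn as the conjugated 1,5-dihydro tautomers; any 1,3-dihydro or 2-hydroxypyrrole tautomer present alongside should converge on the same pyrrole in step 8.

Step 1
Reactants: 1 2-amino-1-(4-methoxyphenyl)ethanone hydrochloride; 2 chloroacetyl chloride
Product: 3 2-chloro-N-[2-(4-methoxyphenyl)-2-oxoethyl]acetamide
Conditions: NaHCO3, EtOAc/H2O, 0 °C → rt
Reagents that add atoms: none
Why: Schotten–Baumann N-acylation, in which the amine is released from its salt only in the presence of the acid chloride, so that amide formation should outrun self-condensation of the α-aminoketone.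

Step 2
Reactants: 3 2-chloro-N-[2-(4-methoxyphenyl)-2-oxoethyl]acetamide
Product: 4 2-(chloromethyl)-5-(4-methoxyphenyl)oxazole
Conditions: POCl3, toluene, 100 °C
Reagents that add atoms: none
Why: Robinson–Gabriel cyclodehydration of a 2-acylamino ketone, in which the amide oxygen closes onto the activated ketone carbon and water is lost, a standard entry to 2-(chloromethyl)-5-aryloxazoles that leaves the primary alkyl chloride untouched.

Step 3
Reactants: 4 2-(chloromethyl)-5-(4-methoxyphenyl)oxazole
Product: 5 4-chloro-2-(chloromethyl)-5-(4-methoxyphenyl)oxazole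
Conditions: NCS (1.05 equiv), MeCN, 50 °C, dark
Reagents that add atoms: N-chlorosuccinimide, O=C1CCC(=O)N1Cl
Why: Electrophilic chlorination of a 5-aryloxazole takes place at C4, the β carbon of the ring enol ether that is further activated through the 4-methoxyphenyl group, and should outpace attack on the benzene ring; done here, it removes the only oxazole C–H before the strong-base step and spares the finished pyrrole any electrophilic chlorination.

Step 4
Reactants: 5 4-chloro-2-(chloromethyl)-5-(4-methoxyphenyl)oxazole; 6 cumylamine (2-phenylpropan-2-amine)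
Product: 7 N-{[4-chloro-5-(4-methoxyphenyl)oxazol-2-yl]methyl}-2-phenylpropan-2-amine
Conditions: K2CO3, NaI (cat.), MeCN, 70 °C
Reagents that add atoms: none
Why: SN2 N-alkylation of a primary amine by a heterobenzylic chloride with Finkelstein assistance, in which the α-tertiary cumyl group should stop the reaction at the secondary amine and the ring chlorine on a non-activated sp2 carbon is not displaced.

Step 5
Reactants: 7 N-{[4-chloro-5-(4-methoxyphenyl)oxazol-2-yl]methyl}-2-phenylpropan-2-amine; 8 trichloroacryloyl chloride
Product: 9 2,3,3-trichloro-N-{[4-chloro-5-(4-methoxyphenyl)oxazol-2-yl]methyl}-N-(2-phenylpropan-2-yl)acrylamide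
Conditions: iPr2NEt, CH2Cl2, 0 °C → rt
Reagents that add atoms: none
Why: N-acylation of a secondary amine by an acid chloride, in which the acyl chloride carbon is far more electrophilic than the dichlorovinyl terminus, so the amide should form without loss of a vinylic chlorine.

Step 6
Reactants: 9 2,3,3-trichloro-N-{[4-chloro-5-(4-methoxyphenyl)oxazol-2-yl]methyl}-N-(2-phenylpropan-2-yl)acrylamide
Product: 12 racemic 3,4-dichloro-5-[4-chloro-5-(4-methoxyphenyl)oxazol-2-yl]-1-(2-phenylpropan-2-yl)-1,5-dihydro-2H-pyrrol-2-one, via lithiated amide 10 (not isolated), via lithium pyrrol-2-olate 11 (not isolated)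
Conditions: 9 added slowly to lithium 2,2,6,6-tetramethylpiperidide (2.2 equiv), THF, −78 °C; then AcOH, −78 °C → rt
Reagents that add atoms: none
Why: Proposed new method: the lithium amide should remove a proton from the CH2 group between oxazole C2 and the amide nitrogen, the only acidic C–H in 9, and the dipole-stabilised, oxazole-conjugated carbanion 10 should add to the dichlorinated alkene carbon and lose chloride from it (addition–elimination, a net vinylic substitution), which creates the bond that becomes pyrrole C2–C3 and shuts the γ-lactam; the ring-closed lactam is more acidic than 9, so a second equivalent of base stores it as the aromatic pyrrol-2-olate 11 until the acetic acid quench. The closest known reaction types are the 5-endo ring closure of α-lithiated N-benzyl-N-cumyl aryl amides and acrylamides and the replacement of β-chlorine in β,β-dichloroacrylic acid derivatives by carbanions. The five-membered ring closes in the 5-endo-trig mode, which should be accessible because the α-chlorine and the bulky nitrogen substituents turn the alkene out of the amide plane and expose its π face to the neighbouring carbanion. The new C5 stereocentre has no controlling element and forms as the racemate; it is configurationally labile through 11 and is erased by the aromatisation in step 8. Two selectivities are needed, C–H deprotonation instead of attack of the base on the trichloroacryloyl group, and closure at the β carbon instead of 4-exo closure at the α carbon; a hydride-free, non-nucleophilic base at −78 °C with the substrate added to the base, the rotamer preference that places the small CH2 arm and not the cumyl group beside the alkene, and the fact that only the β carbon carries leaving groups and leads on to an amide enolate should secure them.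

Step 7
Reactants: 12 racemic 3,4-dichloro-5-[4-chloro-5-(4-methoxyphenyl)oxazol-2-yl]-1-(2-phenylpropan-2-yl)-1,5-dihydro-2H-pyrrol-2-one
Product: 13 racemic 3,4-dichloro-5-[4-chloro-5-(4-methoxyphenyl)oxazol-2-yl]-1,5-dihydro-2H-pyrrol-2-one
Conditions: TFA, anisole (5 equiv), CH2Cl2, rt, under argon
Reagents that add atoms: none
Why: Acidolytic N-dealkylation of an N-cumyl amide (SN1 loss of the tertiary benzylic cation from the O-protonated lactam), with excess anisole as cation trap so that the methoxyphenyl ring of the substrate is not alkylated.

Step 8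
Reactants: 13 racemic 3,4-dichloro-5-[4-chloro-5-(4-methoxyphenyl)oxazol-2-yl]-1,5-dihydro-2H-pyrrol-2-one
Product: 14 4-chloro-5-(4-methoxyphenyl)-2-(3,4,5-trichloro-1H-pyrrol-2-yl)oxazole
Conditions: POCl3, 90 °C
Reagents that add atoms: phosphoryl chloride, O=P(Cl)(Cl)Cl
Why: Deoxychlorination of a lactam that is the keto tautomer of a 2-hydroxypyrrole, the reaction type that turns pyridones into chloropyridines and 3-pyrrolin-2-ones into 2-halopyrroles: O-phosphorylation, exchange of the phosphate for chloride at the iminium carbon and loss of the C5 proton should give the aromatic pyrrole, at which point the racemic stereocentre vanishes.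

Step 9
Reactants: 14 4-chloro-5-(4-methoxyphenyl)-2-(3,4,5-trichloro-1H-pyrrol-2-yl)oxazole
Product: 15 4-[4-chloro-2-(3,4,5-trichloro-1H-pyrrol-2-yl)oxazol-5-yl]phenol
Conditions: BBr3 (4 equiv), CH2Cl2, −78 → 0 °C; then H2O
Reagents that add atoms: none
Why: Lewis acid cleavage of an aryl methyl ether (boron coordination to the ether oxygen, then SN2 attack of bromide on the methyl group), under conditions that should leave the aryl and heteroaryl C–Cl bonds, the oxazole and the N–H pyrrole intact.

Compound list
1 | 2-amino-1-(4-methoxyphenyl)ethanone hydrochloride | Cl.COc1ccc(cc1)C(=O)CN | starting material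
2 | chloroacetyl chloride | ClCC(Cl)=O | starting material
3 | 2-chloro-N-[2-(4-methoxyphenyl)-2-oxoethyl]acetamide | COc1ccc(cc1)C(=O)CNC(=O)CCl | intermediate
4 | 2-(chloromethyl)-5-(4-methoxyphenyl)oxazole | COc1ccc(cc1)-c1cnc(CCl)o1 | intermediate
5 | 4-chloro-2-(chloromethyl)-5-(4-methoxyphenyl)oxazole | COc1ccc(cc1)-c1oc(CCl)nc1Cl | intermediate
6 | cumylamine (2-phenylpropan-2-amine) | CC(C)(N)c1ccccc1 | starting material
7 | N-{[4-chloro-5-(4-methoxyphenyl)oxazol-2-yl]methyl}-2-phenylpropan-2-amine | COc1ccc(cc1)-c1oc(CNC(C)(C)c2ccccc2)nc1Cl | intermediate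
8 | trichloroacryloyl chloride (2,3,3-trichloroprop-2-enoyl chloride) | ClC(Cl)=C(Cl)C(Cl)=O | starting material
9 | 2,3,3-trichloro-N-{[4-chloro-5-(4-methoxyphenyl)oxazol-2-yl]methyl}-N-(2-phenylpropan-2-yl)acrylamide | COc1ccc(cc1)-c1oc(CN(C(=O)C(Cl)=C(Cl)Cl)C(C)(C)c2ccccc2)nc1Cl | intermediate
10 | lithiated amide, the lithium derivative of 9 deprotonated at the N–CH2 carbon (formed in step 6, not isolated) | [Li+].COc1ccc(cc1)-c1oc([CH-]N(C(=O)C(Cl)=C(Cl)Cl)C(C)(C)c2ccccc2)nc1Cl | intermediate
11 | lithium 3,4-dichloro-5-[4-chloro-5-(4-methoxyphenyl)oxazol-2-yl]-1-(2-phenylpropan-2-yl)-1H-pyrrol-2-olate (formed in step 6, not isolated) | [Li+].COc1ccc(cc1)-c1oc(nc1Cl)-c1c(Cl)c(Cl)c([O-])n1C(C)(C)c1ccccc1 | intermediate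
12 | racemic 3,4-dichloro-5-[4-chloro-5-(4-methoxyphenyl)oxazol-2-yl]-1-(2-phenylpropan-2-yl)-1,5-dihydro-2H-pyrrol-2-one | COc1ccc(cc1)-c1oc(nc1Cl)C1N(C(=O)C(Cl)=C1Cl)C(C)(C)c1ccccc1 | intermediate
13 | racemic 3,4-dichloro-5-[4-chloro-5-(4-methoxyphenyl)oxazol-2-yl]-1,5-dihydro-2H-pyrrol-2-one | COc1ccc(cc1)-c1oc(nc1Cl)C1NC(=O)C(Cl)=C1Cl | intermediate
14 | 4-chloro-5-(4-methoxyphenyl)-2-(3,4,5-trichloro-1H-pyrrol-2-yl)oxazole | COc1ccc(cc1)-c1oc(nc1Cl)-c1[nH]c(Cl)c(Cl)c1Cl | intermediate
15 | 4-[4-chloro-2-(3,4,5-trichloro-1H-pyrrol-2-yl)oxazol-5-yl]phenol (no stereocentre) | Oc1ccc(-c2oc(-c3[nH]c(Cl)c(Cl)c3Cl)nc2Cl)cc1 | target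

Total step count: 9
Longest linear sequence: 9 steps (1 → 15)

Steps most likely to fail

Step 6 (proposed new method). The base or the carbanion may be consumed at the trichlorovinyl group, by substitution or electron transfer, before the ring closes, or closure may take place at the α carbon to give a four-membered ring. The fallback uses known chemistry, sets out from 1 and rejoins the route at 14; it brings the pyrrole in preformed instead of building it. Compound 1 would be N-acylated with 2-(trichloroacetyl)pyrrole (Et3N, MeCN; amide formation with loss of chloroform) to give N-[2-(4-methoxyphenyl)-2-oxoethyl]-1H-pyrrole-2-carboxamide F1. Robinson–Gabriel cyclodehydration with POCl3 would give 5-(4-methoxyphenyl)-2-(1H-pyrrol-2-yl)oxazole F2. Exhaustive electrophilic chlorination with NCS (4 equiv, added in portions) at the three pyrrole C–H positions and at oxazole C4 would then lead to 14, from which step 9 follows.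

Step 8. Phosphorylation of the electron-poor lactam oxygen may be too slow, so that self-condensation or oxidation of the 2-hydroxypyrrole tautomer takes over. The fallback sets out from 12 and rejoins at 14; it replaces the C=O to C–Cl exchange by reduction to C–H followed by chlorination. Lactam 12 would be reduced with diisobutylaluminium hydride (i-Bu2AlH, CH2Cl2, −78 °C) to the hemiaminal 3,4-dichloro-5-[4-chloro-5-(4-methoxyphenyl)oxazol-2-yl]-1-(2-phenylpropan-2-yl)-2,5-dihydro-1H-pyrrol-2-ol F3 (mixture of diastereomers, not isolated). On acidic work-up this should lose water and aromatise to 4-chloro-2-[3,4-dichloro-1-(2-phenylpropan-2-yl)-1H-pyrrol-2-yl]-5-(4-methoxyphenyl)oxazole F4. TFA with anisole would remove the cumyl group to give 4-chloro-2-(3,4-dichloro-1H-pyrrol-2-yl)-5-(4-methoxyphenyl)oxazole F5, and NCS (1 equiv) should chlorinate its free pyrrole α position to give 14.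

Step 7. N–C cleavage may stay incomplete on this electron-poor lactam, the cumyl cation may alkylate the methoxyphenyl ring, and the N–H lactam may autoxidise at C5 during isolation. The fallback sets out from 12 and rejoins at 14 without passing through 13. Compound 12 would be heated directly in POCl3, so that the activated iminium ion of the tertiary lactam loses the cumyl cation, in the manner of the von Braun amide degradation of N-tert-alkyl amides, and the resulting cyclic imidoyl chloride aromatises to 14; no new compound arises (F0).

Further compounds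
F1 | step 6 | N-[2-(4-methoxyphenyl)-2-oxoethyl]-1H-pyrrole-2-carboxamide | COc1ccc(cc1)C(=O)CNC(=O)c1ccc[nH]1
F2 | step 6 | 5-(4-methoxyphenyl)-2-(1H-pyrrol-2-yl)oxazole | COc1ccc(cc1)-c1cnc(o1)-c1ccc[nH]1
F3 | step 8 | 3,4-dichloro-5-[4-chloro-5-(4-methoxyphenyl)oxazol-2-yl]-1-(2-phenylpropan-2-yl)-2,5-dihydro-1H-pyrrol-2-ol (mixture of diastereomers) | COc1ccc(cc1)-c1oc(nc1Cl)C1N(C(O)C(Cl)=C1Cl)C(C)(C)c1ccccc1
F4 | step 8 | 4-chloro-2-[3,4-dichloro-1-(2-phenylpropan-2-yl)-1H-pyrrol-2-yl]-5-(4-methoxyphenyl)oxazole | COc1ccc(cc1)-c1oc(nc1Cl)-c1c(Cl)c(Cl)cn1C(C)(C)c1ccccc1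
F5 | step 8 | 4-chloro-2-(3,4-dichloro-1H-pyrrol-2-yl)-5-(4-methoxyphenyl)oxazole | COc1ccc(cc1)-c1oc(nc1Cl)-c1[nH]cc(Cl)c1Cl
F0 | step 7 | none | none
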